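**Assumptions:** "3‑O‑acetyl" is taken as the aryl acetate shown in the SMILES. Iridoid numbering is used throughout: C1 acetal, C3=C4(CO2Me), C5, C6, C7, C8, C9, C10 (the carbon on C8), C11/C12 lactone α‑C and C=O. "β" means the face carrying H‑5 and H‑9. The route is a design on paper; none of it has been run.

## Retrosynthetic overview

1. The E‑benzylidene (C11=CHAr) comes off by an aldol condensation of tetracyclic lactone 8 with 4‑acetoxybenzaldehyde.
2. The acetal/THF ring (O–C10) of 8 comes from an intramolecular oxa‑Michael addition of the C1 lactol onto spirobutenolide 7; this ring forms last.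
3. The spirobutenolide ring of 7 comes from a Bestmann‑ylide annulation of the tertiary α‑hydroxy aldehyde 5.
4. The C8–O bond and the C6=C7 alkene of 5 come from a [2,3]‑sigmatropic allyl selenoxide → selenenate rearrangement of the 6β‑seleno enal 4, made by γ‑selenenylation of the silyl dienol ether of 10‑oxogenipin.
5. The cyclopenta[c]pyran and its C5/C9 stereocentres are bought as genipin; chirality is relayed C5 → C6 → C8 → C10/C1.

## Route

**Step 1**
Reactants: 1, genipin
Product: 2, 10‑oxogenipin (C10 aldehyde, C7=C8 enal, free 1β‑lactol)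
Conditions: activated MnO2 (15 equiv), CH2Cl2, rt; filter and use crude
Reagents that add atoms: none
Why: Chemoselective MnO2 oxidation of the primary allylic alcohol, which reacts much faster than the lactol OH; no stereocentre is touched.

**Step 2**
Reactants: 2, 10‑oxogenipin
Product: 3, 1β‑O‑TBS 10‑silyl dienol ether (C10(OTBS)=C8–C7=C6; enol ether E/Z mixture)
Conditions: TBSOTf (2.5 equiv), Et3N (4 equiv), CH2Cl2, 0 °C → rt
Reagents that add atoms: TBSOTf, CC(C)(C)[Si](C)(C)OS(=O)(=O)C(F)(F)F
Why: Soft enolisation of the enal removes the only conjugated γ‑H (C6) to give the 1‑silyloxydiene, and the lactol OH is silylated in the same pot; C5 and C9 are not acidic and are untouched.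

**Step 3**
Reactants: 3, bis‑silyl dienol ether
Product: 4, 1β‑O‑TBS‑6β‑(phenylseleno)‑10‑oxogenipin (γ‑seleno enal, C7=C8 restored)
Conditions: PhSeCl (1.05 equiv), pyridine (cat.), CH2Cl2, −78 °C
Reagents that add atoms: PhSeCl, Cl[Se]c1ccccc1
Why: Vinylogous (γ‑selective) electrophilic selenenylation of a silyl dienol ether; PhSe+ attacks C6 on the convex β‑face, syn to H‑5 and anti to the C4–CO2Me side of the pyran ring, which sets C6.

**Step 4 (key step)**
Reactants: 4, 6β‑selenide
Product: 5, 1β‑O‑TBS‑8β‑hydroxy‑10‑oxo‑Δ6 compound (tertiary allylic α‑hydroxy aldehyde; OH on the H‑9 face, CHO on the concave face)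
Conditions: mCPBA (1.0 equiv), CH2Cl2, −78 °C; then pyridine/H2O, −78 → 0 °C
Reagents that add atoms: mCPBA, OOC(=O)c1cccc(Cl)c1 (one O)
Why: The allyl selenoxide undergoes a suprafacial [2,3]‑sigmatropic rearrangement to the selenenate, far below the temperature of syn‑elimination, moving O from Se to C8 on the β‑face and the alkene to C6=C7; hydrolysis of the selenenate gives the alcohol, with chirality transferred from C6 to the new C8 quaternary centre.

**Step 5**
Reactants: 5, α‑hydroxy aldehyde; 6, Bestmann ylide (ketenylidene)triphenylphosphorane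
Product: 7, 1β‑O‑TBS spirobutenolide (C8–O–C12(=O)–C11H=C10H, spiro at C8; C6=C7 retained)
Conditions: Ph3P=C=C=O (1.5 equiv), toluene, 80 °C
Reagents that add atoms: 6, O=C=C=P(c1ccccc1)(c1ccccc1)c1ccccc1 (C2O unit)
Why: The tertiary OH adds to the ketene ylide to give an acyl‑stabilised ylide that closes by intramolecular Wittig reaction on the adjacent non‑enolisable aldehyde (Bestmann butenolide annulation); C8 is not affected.

**Step 6**
Reactants: 7, spirobutenolide
Product: 8, tetracyclic lactone (the target lacking the 4‑acetoxybenzylidene; C11 = CH2)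
Conditions: TBAF (1.1 equiv), THF, 0 °C → rt; aq. NH4Cl
Reagents that add atoms: none
Why: Desilylation frees the lactolate, which anomerises by ring–chain tautomerism; the 1α‑oxygen then adds 5‑exo‑trig to C10 of the butenolide (intramolecular oxa‑Michael). Only the cis‑fused bis‑five‑membered ring system is geometrically possible, so C1 and C10 are dictated by C8/C9.

**Step 7**
Reactants: 8, tetracyclic lactone; 9, 4‑acetoxybenzaldehyde
Product: 10, 3‑O‑acetylprismatomerin
Conditions: LiHMDS (1.05 equiv), THF, −78 °C; then 9, −78 °C; then Ac2O, DMAP, −78 → 0 °C; then DBU, 0 °C → rt (one pot)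
Reagents that add atoms: 9, CC(=O)Oc1ccc(C=O)cc1 (ArCH unit). Ac2O only activates the aldol OH and its atoms are not retained.
Why: Aldol addition of the lactone lithium enolate, in‑situ O‑acetylation and E1cB elimination (aldol condensation) give the thermodynamically preferred E‑benzylidene with the aryl anti to the lactone C=O; excess Ac2O re‑acetylates any phenoxide that forms.

## Compound list

1 | Genipin, methyl (1R,4aS,7aS)‑1‑hydroxy‑7‑(hydroxymethyl)‑1,4a,5,7a‑tetrahydrocyclopenta[c]pyran‑4‑carboxylate | COC(=O)C1=CO[C@@H](O)[C@H]2[C@@H]1CC=C2CO | starting material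

2 | 10‑Oxogenipin (7‑formyl analogue of 1) | COC(=O)C1=CO[C@@H](O)[C@H]2[C@@H]1CC=C2C=O | intermediate

3 | Methyl 1β‑(TBS‑oxy)‑7‑[(TBS‑oxy)methylidene]‑1,4a,7,7a‑tetrahydrocyclopenta[c]pyran‑4‑carboxylate (cis H‑4a/H‑7a; enol ether E/Z mixture) | COC(=O)C1=CO[C@@H](O[Si](C)(C)C(C)(C)C)[C@H]2[C@@H]1C=CC2=CO[Si](C)(C)C(C)(C)C | intermediate

4 | 1β‑O‑TBS‑6β‑(phenylseleno)‑10‑oxogenipin (SePh cis to H‑5) | COC(=O)C1=CO[C@@H](O[Si](C)(C)C(C)(C)C)[C@H]2[C@@H]1[C@H]([Se]c3ccccc3)C=C2C=O | intermediate

5 | 1β‑O‑TBS‑8β‑hydroxy‑8α‑formyl‑Δ6 iridoid (OH cis to H‑9) | COC(=O)C1=CO[C@@H](O[Si](C)(C)C(C)(C)C)[C@H]2[C@@H]1C=C[C@@]2(O)C=O | intermediate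

6 | Bestmann ylide, (triphenylphosphoranylidene)ketene | O=C=C=P(c1ccccc1)(c1ccccc1)c1ccccc1 | starting material

7 | 1β‑O‑TBS C8‑spirobutenolide (lactone O on β‑face, C10=C11) | COC(=O)C1=CO[C@@H](O[Si](C)(C)C(C)(C)C)[C@H]2[C@@H]1C=C[C@]23OC(=O)C=C3 | intermediate

8 | Des‑arylidene tetracyclic lactone (plumericin core, C11 = CH2) | COC(=O)C1=CO[C@@H]2O[C@H]3CC(=O)O[C@]34C=C[C@H]1[C@H]24 | intermediate

9 | 4‑Acetoxybenzaldehyde | CC(=O)Oc1ccc(C=O)cc1 | starting material

10 | 3‑O‑Acetylprismatomerin | COC(=O)C1=CO[C@@H]2O[C@H]3/C(=C\c4ccc(OC(C)=O)cc4)C(=O)O[C@]34C=C[C@H]1[C@H]24 | target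

## Summary

Total steps: 7. Longest linear sequence: 7 (from genipin).

Steps most likely to fail, with fallbacks:

- **Step 3 (γ/β‑face selenenylation, which fixes the outcome of the step‑4 rearrangement).** If α‑attack, poor facial control, or a sluggish deconjugating rearrangement intervenes, change how the C8–O bond is made. Homologate 2 first (HWE to the dienoate, oxa‑Michael of the C1 OH onto C10, ester cleavage), then close the spirolactone by phenylselenolactonisation of the C12 acid onto C7=C8 followed by selenoxide elimination (or iodolactonisation/DBU), arriving at 8 directly.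
- **Step 5 (Bestmann annulation on a hindered tertiary alcohol; risk of α‑ketol shift on heating).** Make the C10–C11 bond first instead: Reformatsky addition of BrZnCH2CO2t‑Bu to the aldehyde of 5, lactonisation onto the C8 OH, then β‑elimination to 7 (or direct acid‑mediated acetalisation of the C10 OH with C1 to give 8).
- **Step 7 (enolate β‑alkoxide expulsion, aryl acetate lability).** Reverse the order in a plumieride‑type sequence: Morita–Baylis–Hillman reaction of butenolide 7 with 9, acetylation of the carbinol, then fluoride‑triggered desilylation and SN2′ (oxa‑Michael/E1cB) cyclisation of the lactol onto C10 with loss of acetate, forming the THF ring and the E‑benzylidene in one operation.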